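The route rests on cutting the C7–C8 bond of the nonadienoate chain. This is the sp2–sp3 bond between the (E)-C6=C7 alkene and the two-carbon tether (C8–C9) to quaternary C2 of the dihydropyran ring of the chroman. In one operation, 9-BBN hydroboration of an (S)-2-vinylchroman and B-alkyl Suzuki–Miyaura coupling with a (2Z,6E)-iodo dienoate join a C13 and a C10 half. The stereocentre and both alkene geometries are already fixed at that point. The step exploits two features. C8–C9 is the vinyl group left by an enantioselective SN2′ closure of the O1–C2 bond, and fully substituted C2 forces boron onto the terminal carbon. The precursors are a vinylchroman and an alkenyl iodide.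

Key step: step 10

Assumption: the sense of induction in step 5 depends on the ligand antipode, so the commercial antipode that gives the (S)-vinylchroman is chosen by one test run. 9-BBN is written as its monomer.

Step 1
Reactants: 1 2,4-dihydroxy-6-methylbenzaldehyde
Product: 2 2-hydroxy-6-methyl-4-[(triisopropylsilyl)oxy]benzaldehyde
Conditions: TIPSCl (1.05 equiv), imidazole, DMF, 0 °C → rt
Reagents that add atoms: triisopropylsilyl chloride CC(C)[Si](Cl)(C(C)C)C(C)C
Why: Silyl ether protection should take the more acidic, unhindered 4-OH, because the 2-OH is held in a hydrogen bond to the neighbouring aldehyde.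

Step 2
Reactants: 2 2-hydroxy-6-methyl-4-[(triisopropylsilyl)oxy]benzaldehyde
Product: 3 2-ethenyl-3-methyl-5-[(triisopropylsilyl)oxy]phenol
Conditions: MePPh3Br (2.5 equiv), KOtBu (2.4 equiv), THF, 0 °C → rt
Reagents that add atoms: methyltriphenylphosphonium bromide C[P+](c1ccccc1)(c1ccccc1)c1ccccc1.[Br-]
Why: In this Wittig methylenation the first equivalent of ylide only deprotonates the phenol, the excess olefinates the aldehyde, and the aryl TIPS ether tolerates the ylide.

Step 3
Reactants: 4 but-2-yn-1-ol, 5 sodium bis(2-methoxyethoxy)aluminium hydride (Red-Al)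
Product: 7 (Z)-3-iodobut-2-en-1-ol, via cyclic alkenylaluminate 6 (not isolated)
Conditions: Red-Al, THF, 0 °C → rt; then I2, THF, −78 → 0 °C
Reagents that add atoms: iodine II
Why: Hydroxyl-directed trans-hydroalumination of the propargylic alcohol places aluminium at C3 in a five-membered aluminate, and iodinolysis with retention should give only the (Z)-alkenyl iodide.

Step 4
Reactants: 3 2-ethenyl-3-methyl-5-[(triisopropylsilyl)oxy]phenol, 8 9-borabicyclo[3.3.1]nonane (9-BBN), 7 (Z)-3-iodobut-2-en-1-ol
Product: 10 (Z)-5-{2-hydroxy-6-methyl-4-[(triisopropylsilyl)oxy]phenyl}-3-methylpent-2-en-1-ol, via O,C-bis(9-BBN) adduct 9 (not isolated)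
Conditions: 9-BBN (2.3 equiv), THF, 0 °C → rt; then 3 M aq K3PO4, 7, Pd(dppf)Cl2 (5 mol %), DMF, rt
Reagents that add atoms: none
Why: 9-BBN borylates the phenol transiently and adds to the terminal carbon of the twisted 2,6-disubstituted styrene, and B-alkyl Suzuki–Miyaura coupling with retention at the alkenyl iodide should give the geometrically pure (Z)-trisubstituted allylic alcohol.

Step 5
Reactants: 10 (Z)-5-{2-hydroxy-6-methyl-4-[(triisopropylsilyl)oxy]phenyl}-3-methylpent-2-en-1-ol
Product: 11 (2S)-2-ethenyl-2,5-dimethyl-7-[(triisopropylsilyl)oxy]-3,4-dihydro-2H-chromene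
Conditions: [DTBM-MeO-BIPHEP](AuCl)2 (2.5 mol %, chosen antipode), AgNTf2 (5 mol %), 4 Å MS, toluene, 0 °C → rt
Reagents that add atoms: none
Why: In this gold(I)-catalysed enantioselective dehydrative allylic etherification (formal SN2′), the chiral digold complex differentiates the faces of the (Z)-alkene in a 6-exo-trig anti-oxyauration by the phenol at the methyl-bearing carbon, and anti-elimination of Au/OH then releases water and the vinyl group, setting C2 as S.

Step 6
Reactants: 12 pent-4-yn-1-ol
Product: 14 (E)-5-iodo-4-methylpent-4-en-1-ol, via (E)-alkenyldimethylalane 13 (not isolated)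
Conditions: Me3Al (3 equiv), Cp2ZrCl2 (0.25 equiv), CH2Cl2, 0 °C → rt; then I2, THF, −30 → 0 °C
Reagents that add atoms: trimethylaluminium C[Al](C)C; iodine II
Why: Zirconium-catalysed Negishi carboalumination adds Me–Al syn with aluminium at the terminus, and iodinolysis with retention fixes the (E)-alkenyl iodide.

Step 7
Reactants: 14 (E)-5-iodo-4-methylpent-4-en-1-ol
Product: 15 (E)-5-iodo-4-methylpent-4-enal
Conditions: TEMPO (10 mol %), PhI(OAc)2 (1.1 equiv), CH2Cl2, rt
Reagents that add atoms: none
Why: Oxoammonium (TEMPO) oxidation of the primary alcohol stops at the aldehyde and leaves the alkenyl iodide untouched.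

Step 8
Reactants: 16 methyl 2-[bis(2,2,2-trifluoroethoxy)phosphoryl]acetate
Product: 17 methyl 2-[bis(2,2,2-trifluoroethoxy)phosphoryl]propanoate (racemic)
Conditions: KOtBu (1.0 equiv), THF, 0 °C; MeI, 0 °C → rt
Reagents that add atoms: iodomethane CI
Why: C-alkylation of the stabilised phosphonate carbanion with one equivalent of base and MeI gives the α-methyl reagent, and its stereocentre is lost in step 9.

Step 9
Reactants: 15 (E)-5-iodo-4-methylpent-4-enal, 17 methyl 2-[bis(2,2,2-trifluoroethoxy)phosphoryl]propanoate
Product: 18 methyl (2Z,6E)-7-iodo-2,6-dimethylhepta-2,6-dienoate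
Conditions: KHMDS, 18-crown-6, THF, −78 °C
Reagents that add atoms: none
Why: In the Still–Gennari olefination the electron-poor trifluoroethyl phosphonate with a dissociated potassium ion collapses quickly from the kinetic adduct, which should place the ester cis to the chain, that is (2Z).

Step 10
Reactants: 11 (2S)-2-ethenyl-2,5-dimethyl-7-[(triisopropylsilyl)oxy]-3,4-dihydro-2H-chromene, 8 9-borabicyclo[3.3.1]nonane (9-BBN), 18 methyl (2Z,6E)-7-iodo-2,6-dimethylhepta-2,6-dienoate
Product: 20 methyl (2Z,6E)-9-{(2R)-2,5-dimethyl-7-[(triisopropylsilyl)oxy]-3,4-dihydro-2H-chromen-2-yl}-2,6-dimethylnona-2,6-dienoate, via B-alkyl-9-BBN 19 (not isolated)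
Conditions: 9-BBN (1.5 equiv), THF, rt → 40 °C; then 3 M aq K3PO4, 18, Pd(dppf)Cl2 (5 mol %), AsPh3 (10 mol %), DMF, rt
Reagents that add atoms: none
Why: 9-BBN adds syn and anti-Markovnikov to the only alkene of 11, with the fully substituted C2 next to the vinyl group directing boron to the terminal carbon, so primary borane 19 forms with oxygen γ to boron and no β-alkoxy elimination can occur. Aqueous K3PO4 destroys residual B–H and converts 19 into its hydroxyborate; Pd(0) then inserts into the C(sp2)–I bond of 18 with retention, the primary alkyl group passes from boron to palladium, and reductive elimination forges C7–C8 of 20, which the wide bite angle of dppf makes faster than β-hydride elimination. The closest known reaction type is the one-pot hydroboration/B-alkyl Suzuki–Miyaura coupling of a terminal alkene with an (E)-alkenyl iodide. No ring is closed and no stereocentre is created: C2 is a non-epimerisable quaternary centre that is carried through (its descriptor changes from S to R only through CIP ranking), and the (6E) geometry is inherited stereospecifically from 18. The selectivity needed is chemoselectivity, secured by the order of addition (18 meets no B–H), by the far higher reactivity of the alkenyl iodide than of any other bond towards Pd(0), and by a mild phosphate base at room temperature that spares the methyl ester, the (Z)-enoate and the aryl TIPS ether.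

Step 11
Reactants: 20 methyl (2Z,6E)-9-{(2R)-2,5-dimethyl-7-[(triisopropylsilyl)oxy]-3,4-dihydro-2H-chromen-2-yl}-2,6-dimethylnona-2,6-dienoate
Product: 21 methyl (2Z,6E)-9-[(2R)-7-hydroxy-2,5-dimethyl-3,4-dihydro-2H-chromen-2-yl]-2,6-dimethylnona-2,6-dienoate (CNP0319148.1)
Conditions: TBAF (1.1 equiv), AcOH (1.1 equiv), THF, 0 °C
Reagents that add atoms: none
Why: Fluoride-mediated cleavage of the aryl silyl ether is fast at 0 °C, and the acetic acid buffer keeps the medium from harming the methyl ester or the (Z)-enoate.

Compound list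
1 | 2,4-dihydroxy-6-methylbenzaldehyde | O=Cc1c(C)cc(O)cc1O | starting material
2 | 2-hydroxy-6-methyl-4-[(triisopropylsilyl)oxy]benzaldehyde | O=Cc1c(C)cc(O[Si](C(C)C)(C(C)C)C(C)C)cc1O | intermediate
3 | 2-ethenyl-3-methyl-5-[(triisopropylsilyl)oxy]phenol | C=Cc1c(C)cc(O[Si](C(C)C)(C(C)C)C(C)C)cc1O | intermediate
4 | but-2-yn-1-ol | CC#CCO | starting material
5 | sodium bis(2-methoxyethoxy)aluminium hydride (Red-Al) | [Na+].[AlH2-](OCCOC)OCCOC | starting material
6 | sodium 2,2-bis(2-methoxyethoxy)-3-methyl-1-oxa-2-aluminatacyclopent-3-ene (cyclic alkenylaluminate, not isolated) | [Na+].CC1=CCO[Al-]1(OCCOC)OCCOC | intermediate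
7 | (Z)-3-iodobut-2-en-1-ol | C/C(I)=C/CO | intermediate
8 | 9-borabicyclo[3.3.1]nonane (9-BBN, monomer formula) | B1C2CCCC1CCC2 | starting material
9 | O,C-bis(9-BBN) adduct of 3: aryl borinate carrying a 2-(9-BBN)ethyl group (not isolated) | Cc1cc(O[Si](C(C)C)(C(C)C)C(C)C)cc(OB2C3CCCC2CCC3)c1CCB1C2CCCC1CCC2 | intermediate
10 | (Z)-5-{2-hydroxy-6-methyl-4-[(triisopropylsilyl)oxy]phenyl}-3-methylpent-2-en-1-ol | C/C(CCc1c(C)cc(O[Si](C(C)C)(C(C)C)C(C)C)cc1O)=C/CO | intermediate
11 | (2S)-2-ethenyl-2,5-dimethyl-7-[(triisopropylsilyl)oxy]-3,4-dihydro-2H-chromene | C=C[C@]1(C)CCc2c(C)cc(O[Si](C(C)C)(C(C)C)C(C)C)cc2O1 | intermediate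
12 | pent-4-yn-1-ol | C#CCCCO | starting material
13 | (E)-alkenyldimethylalane, O-dimethylaluminium alkoxide (not isolated) | C[Al](C)/C=C(\C)CCCO[Al](C)C | intermediate
14 | (E)-5-iodo-4-methylpent-4-en-1-ol | OCCC/C(C)=C/I | intermediate
15 | (E)-5-iodo-4-methylpent-4-enal | O=CCC/C(C)=C/I | intermediate
16 | methyl 2-[bis(2,2,2-trifluoroethoxy)phosphoryl]acetate | COC(=O)CP(=O)(OCC(F)(F)F)OCC(F)(F)F | starting material
17 | methyl 2-[bis(2,2,2-trifluoroethoxy)phosphoryl]propanoate (racemic) | COC(=O)C(C)P(=O)(OCC(F)(F)F)OCC(F)(F)F | intermediate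
18 | methyl (2Z,6E)-7-iodo-2,6-dimethylhepta-2,6-dienoate | COC(=O)/C(C)=C\CC/C(C)=C/I | intermediate
19 | 9-{2-[(2R)-2,5-dimethyl-7-[(triisopropylsilyl)oxy]-3,4-dihydro-2H-chromen-2-yl]ethyl}-9-BBN (not isolated) | B1(C2CCCC1CCC2)CC[C@]3(C)CCc4c(C)cc(O[Si](C(C)C)(C(C)C)C(C)C)cc4O3 | intermediate
20 | methyl (2Z,6E)-9-{(2R)-2,5-dimethyl-7-[(triisopropylsilyl)oxy]-3,4-dihydro-2H-chromen-2-yl}-2,6-dimethylnona-2,6-dienoate | COC(=O)/C(C)=C\CC/C(C)=C/CC[C@]1(C)CCc2c(C)cc(O[Si](C(C)C)(C(C)C)C(C)C)cc2O1 | intermediate
21 | methyl (2Z,6E)-9-[(2R)-7-hydroxy-2,5-dimethyl-3,4-dihydro-2H-chromen-2-yl]-2,6-dimethylnona-2,6-dienoate | COC(=O)/C(C)=C\CC/C(C)=C/CC[C@]1(C)CCc2c(C)cc(O)cc2O1 | target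

Total step count: 11
Longest linear sequence: 6 steps (steps 1, 2, 4, 5, 10, 11, from compound 1)

Steps most likely to fail

Step 10. Hydroboration of the vinyl group next to the fully substituted C2 may be slow. At the palladium stage the primary alkyl group may be lost by protodeboronation or β-hydride elimination, and the aqueous base may begin to saponify the ester. The fallback forms the same bond without base or water and sets out from 11. Hydroboration to 19 followed by oxidation (NaBO3·4H2O) should give the primary alcohol 2-[(2S)-2,5-dimethyl-7-[(triisopropylsilyl)oxy]-3,4-dihydro-2H-chromen-2-yl]ethanol F1. Appel iodination (I2, PPh3, imidazole) converts it into the primary iodide F2. Zinc insertion (Zn dust, LiCl, THF) gives the alkylzinc iodide F3. Negishi coupling of F3 with 18 (Pd(dppf)Cl2, THF) comes back to the route at 20.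

Step 5. Facial selectivity at the trisubstituted alkene may be poor, or a proton-catalysed ionisation to the allyl cation may run beside the gold cycle and erode the enantiomeric purity. The fallback changes to palladium π-allyl chemistry and sets out from 10. Chemoselective acylation of the primary allylic alcohol (ClCO2Me, pyridine, CH2Cl2, −20 °C) should give the (Z)-allyl methyl carbonate F4. An asymmetric allylic alkylation of Tsuji–Trost type follows, using Pd2(dba)3, the C2-symmetric trans-cyclohexane-1,2-diamine bis(2-diphenylphosphinobenzamide) ligand of the appropriate antipode and AcOH in CH2Cl2. It closes the O1–C2 bond through the faster-cyclising π-allyl diastereomer and comes back at 11.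

Step 2. Phenoxide formation may slow the attack of the ylide on the doubly ortho-substituted aldehyde, and the electron-rich vinylphenol may oligomerise on concentration. The fallback replaces olefination by addition and elimination and sets out from 2. MeMgBr (2.2 equiv, THF, 0 °C) should give the benzylic alcohol 2-(1-hydroxyethyl)-3-methyl-5-[(triisopropylsilyl)oxy]phenol F5. Mild dehydration (cat. PPTS, toluene, heat) proceeds through the o-quinone methide and a 1,5-hydrogen shift and comes back at 3, which is then carried as a solution directly into step 4.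

Further compounds
F1 | step 10 | 2-[(2S)-2,5-dimethyl-7-[(triisopropylsilyl)oxy]-3,4-dihydro-2H-chromen-2-yl]ethanol | OCC[C@]1(C)CCc2c(C)cc(O[Si](C(C)C)(C(C)C)C(C)C)cc2O1
F2 | step 10 | (2S)-2-(2-iodoethyl)-2,5-dimethyl-7-[(triisopropylsilyl)oxy]-3,4-dihydro-2H-chromene | ICC[C@]1(C)CCc2c(C)cc(O[Si](C(C)C)(C(C)C)C(C)C)cc2O1
F3 | step 10 | {2-[(2S)-2,5-dimethyl-7-[(triisopropylsilyl)oxy]-3,4-dihydro-2H-chromen-2-yl]ethyl}zinc iodide | I[Zn]CC[C@]1(C)CCc2c(C)cc(O[Si](C(C)C)(C(C)C)C(C)C)cc2O1
F4 | step 5 | (Z)-5-{2-hydroxy-6-methyl-4-[(triisopropylsilyl)oxy]phenyl}-3-methylpent-2-en-1-yl methyl carbonate | C/C(CCc1c(C)cc(O[Si](C(C)C)(C(C)C)C(C)C)cc1O)=C/COC(=O)OC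
F5 | step 2 | 2-(1-hydroxyethyl)-3-methyl-5-[(triisopropylsilyl)oxy]phenol (racemic) | CC(O)c1c(C)cc(O[Si](C(C)C)(C(C)C)C(C)C)cc1O
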